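**Retrosynthetic overview**

1. Target 17 ⇐ global hydrogenolysis (eight benzyl ethers, C8–Br) and deacetylation of the protected dimer 15.
2. 15 ⇐ one operation on acylal 10 (a trans-2-aryl-2,3-dihydrobenzofuran-3-carbaldehyde diacetate) and 8-bromo-penta-O-benzyl-(+)-gallocatechin 13: the pyran C-ring of the fisetinidol unit (O1, C2, C3, C4, C4a, C8a) is made by enlarging the five-membered dihydrofuran ring of 10 (1,2-shift of C2 onto the exocyclic carbon, which becomes C3), and the C4 cation so formed is joined to C6 of 13.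
3. Enabling feature: C4 is benzylic to an A-ring that carries O1 ortho and O7 para to C4a, so a C4 cation is far better stabilised than the exocyclic acyloxycarbenium ion it comes from; C2 carries O1 and the B-ring and so migrates readily; the acetoxy group on C3 then holds C4 as a five-membered acetoxonium ring and steers the D-ring trans.
4. 10 ⇐ dihydrobenzofuran ester 8 by Rh(II)-carbenoid C–H insertion of aryl diazoacetate 6 (sets C2) ⇐ aryl bromide 4 ⇐ 4-bromoresorcinol 1 + benzylic chloride 3; 13 ⇐ (+)-gallocatechin 11 (benzylation, C8 bromination).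
5. Ring order: the aromatic rings and the gallocatechin pyran ring are bought; dihydrofuran ring (step 5) → fisetinidol pyran ring by ring enlargement with simultaneous interflavan bond formation (step 10).

Key step: step 10

Assumption: (+)-gallocatechin (2R,3S), compounds 1 and 3 and the Reformatsky reagent solution are taken as purchasable, and the enantiomer of the Rh(II) catalyst that delivers the (2S) series in step 5 is used (written as Rh2(R-PTTL)4).

**Route**

Step 1
Reactants: 1 4-bromoresorcinol
Product: 2 5-(benzyloxy)-2-bromophenol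
Conditions: BnBr (1.0 equiv), K2CO3 (1.0 equiv), acetone, rt; chromatography
Reagents that add atoms: benzyl bromide, BrCc1ccccc1
Why: Williamson etherification in which the hydroxyl para to bromine (unhindered, not hydrogen-bonded to Br) should react first, the regioisomer and the bis-ether being removed by chromatography.

Step 2
Reactants: 2 5-(benzyloxy)-2-bromophenol; 3 3,4-bis(benzyloxy)benzyl chloride
Product: 4 4-(benzyloxy)-2-{[3,4-bis(benzyloxy)phenyl]methoxy}-1-bromobenzene
Conditions: K2CO3, cat. Bu4NI, DMF, 60 °C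
Reagents that add atoms: none
Why: Williamson etherification of the remaining phenol with an activated benzylic chloride under iodide catalysis.

Step 3
Reactants: 4 4-(benzyloxy)-2-{[3,4-bis(benzyloxy)phenyl]methoxy}-1-bromobenzene
Product: 5 ethyl 2-[4-(benzyloxy)-2-{[3,4-bis(benzyloxy)phenyl]methoxy}phenyl]acetate
Conditions: BrZnCH2CO2Et (1.5 equiv), Pd2(dba)3 (1 mol %), XPhos (4 mol %), THF, 60 °C
Reagents that add atoms: (2-ethoxy-2-oxoethyl)zinc bromide, CCOC(=O)C[Zn]Br
Why: Negishi coupling of a Reformatsky reagent (Pd-catalysed arylation of a zinc ester enolate), which tolerates electron-rich ortho-alkoxy aryl bromides and benzyl ethers.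

Step 4
Reactants: 5 ethyl 2-[4-(benzyloxy)-2-{[3,4-bis(benzyloxy)phenyl]methoxy}phenyl]acetate
Product: 6 ethyl 2-diazo-2-[4-(benzyloxy)-2-{[3,4-bis(benzyloxy)phenyl]methoxy}phenyl]acetate
Conditions: p-ABSA (1.3 equiv), DBU (1.5 equiv), MeCN, 0 °C → rt
Reagents that add atoms: 4-acetamidobenzenesulfonyl azide, CC(=O)Nc1ccc(cc1)S(=O)(=O)N=[N+]=[N-]
Why: Regitz diazo transfer to the benzylic ester methylene gives the donor/acceptor diazo compound.

Step 5
Reactants: 6 ethyl 2-diazo-2-[4-(benzyloxy)-2-{[3,4-bis(benzyloxy)phenyl]methoxy}phenyl]acetate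
Product: 8 ethyl (2S,3S)-6-(benzyloxy)-2-[3,4-bis(benzyloxy)phenyl]-2,3-dihydro-1-benzofuran-3-carboxylate (2,3-trans), via cis-(2S,3R) insertion product 7 (not isolated)
Conditions: Rh2(R-PTTL)4 (1 mol %), toluene, −60 °C; then NaOEt (0.3 equiv), EtOH, rt
Reagents that add atoms: none
Why: Intramolecular Rh(II)-carbenoid 1,5-insertion into the ether-activated benzylic C–H bond closes the dihydrofuran ring, the chiral carboxylate ligands choosing one of the two enantiotopic benzylic hydrogens and so fixing C2 as S, and the kinetic cis ester is then epimerised at C3 only (ethoxide, thermodynamic trans) so that the B-ring is kept away from the ester-derived carbon in step 10.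

Step 6
Reactants: 8 ethyl (2S,3S)-6-(benzyloxy)-2-[3,4-bis(benzyloxy)phenyl]-2,3-dihydro-1-benzofuran-3-carboxylate
Product: 9 (2S,3S)-6-(benzyloxy)-2-[3,4-bis(benzyloxy)phenyl]-2,3-dihydro-1-benzofuran-3-carbaldehyde
Conditions: DIBAL-H (1.1 equiv), CH2Cl2, −78 °C; Rochelle salt work-up
Reagents that add atoms: none
Why: Half-reduction of the ester through the aluminium hemiacetal that is stable at −78 °C, the trans arrangement already being the thermodynamic one so that C3 cannot drift.

Step 7
Reactants: 9 (2S,3S)-6-(benzyloxy)-2-[3,4-bis(benzyloxy)phenyl]-2,3-dihydro-1-benzofuran-3-carbaldehyde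
Product: 10 [(2S,3S)-6-(benzyloxy)-2-[3,4-bis(benzyloxy)phenyl]-2,3-dihydro-1-benzofuran-3-yl]methanediyl diacetate (acylal)
Conditions: Ac2O (3 equiv), Sc(OTf)3 (1 mol %), CH2Cl2, 0 °C
Reagents that add atoms: acetic anhydride, CC(=O)OC(C)=O
Why: Lewis-acid-catalysed acylal formation (addition of acetic anhydride across the C=O), in which the acetate-rich medium should capture the acyloxycarbenium intermediate before it can rearrange.

Step 8
Reactants: 11 (+)-gallocatechin
Product: 12 5,7,3',4',5'-penta-O-benzyl-(+)-gallocatechin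
Conditions: BnBr (5.5 equiv), K2CO3, DMF, 0 °C → rt, Ar
Reagents that add atoms: benzyl bromide, BrCc1ccccc1
Why: Williamson benzylation of the five phenols only, since carbonate does not deprotonate the secondary 3-OH.

Step 9
Reactants: 12 5,7,3',4',5'-penta-O-benzyl-(+)-gallocatechin
Product: 13 8-bromo-5,7,3',4',5'-penta-O-benzyl-(+)-gallocatechin
Conditions: NBS (1.0 equiv), CH2Cl2, −78 → 0 °C
Reagents that add atoms: N-bromosuccinimide, BrN1C(=O)CCC1=O
Why: Electrophilic aromatic bromination of the phloroglucinol-type A-ring, which in 5,7-di-O-benzyl flavan-3-ols takes place at C8 and leaves C6 as the only free nucleophilic position.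

Step 10
Reactants: 10 [(2S,3S)-6-(benzyloxy)-2-[3,4-bis(benzyloxy)phenyl]-2,3-dihydro-1-benzofuran-3-yl]methanediyl diacetate; 13 8-bromo-5,7,3',4',5'-penta-O-benzyl-(+)-gallocatechin
Product: 15 protected 3-O-acetyl 8-bromo dimer, via flavan-3,4-diyl acetoxonium triflate 14 (not isolated)
Conditions: TMSOTf (1.2 equiv), CH2Cl2, 4 Å MS, −78 → −40 °C; then 13 (2.5 equiv), −78 → −30 °C; Et3N quench
Reagents that add atoms: none
Why: Proposed new method: TMSOTf removes one acetate of the acylal as TMSOAc, and the exocyclic acyloxycarbenium ion (a poorly stabilised cation) is expected to undergo a Wagner–Meerwein 1,2-shift of C2 (the benzofuran carbon bearing O1 and the B-ring) from the benzofuran C3 to the carbenium carbon, which enlarges the five-membered ring to the pyran and moves the charge to C4, now a benzylic cation with O1 ortho and the 7-benzyloxy group para; the closest known reaction types are the acid-induced aldehyde–ketone (retro-semipinacol) 1,2-shift and the ring enlargement of cycloalkylcarbinyl cations, while the second half is the established 3-O-acyl-assisted Friedel–Crafts coupling of flavan-4-yl cations with 8-bromoflavan-3-ols. The pyran ring is thus closed by ring enlargement (the C2–C3 bond forms as the old C2–C4 bond breaks, with retention at the migrating C2), and the C4 cation is at once closed to the cis-fused five-membered acetoxonium ring of 14 by 5-exo attack of the 3-acetoxy carbonyl oxygen, which makes the sequence downhill and gives the ion a resting state before the arene is added. C3 is set in the shift, the trigonal carbenium carbon receiving C2 on the face that leaves the acetoxy group anti to the B-ring, and because the shift stays reversible until 14 forms the diequatorial 2,3-trans ion should accumulate; C4 is set by the acetoxonium ring, which the arene opens with inversion, i.e. trans to O3 (4α). The step needs C2 to migrate instead of the hydrogen on the benzofuran C3 (a hydride shift would end in a benzofuran), which is secured by the two donors on C2 (O1 and the electron-rich aryl group) that stabilise the bridged transition state, by the trans geometry of 10 that keeps the B-ring away from the carbenium carbon, and by adding the nucleophile only after ionisation; it also needs attack through C6 of 13, which the bromine at C8 enforces.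

Step 11
Reactants: 15 protected 3-O-acetyl 8-bromo dimer
Product: 16 protected 8-bromo dimer
Conditions: K2CO3 (0.5 equiv), MeOH/THF, rt
Reagents that add atoms: none
Why: Base-catalysed transesterification (methanolysis) removes the secondary acetate without touching benzyl ethers, the aryl bromide or the interflavan bond.

Step 12
Reactants: 16 protected 8-bromo dimer
Product: 17 target
Conditions: H2 (1 atm), 20 % Pd(OH)2/C, Et3N (1.5 equiv), THF/MeOH/H2O, rt; filtration, lyophilisation under Ar
Reagents that add atoms: none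
Why: Catalytic hydrogenolysis cleaves all eight benzyl ethers and the C8–Br bond in one operation (amine traps HBr) and leaves the C4–C6 bond and all five stereocentres untouched.

**Compound list**

1 | 4-bromoresorcinol (4-bromobenzene-1,3-diol) | Oc1ccc(Br)c(O)c1 | starting material
2 | 5-(benzyloxy)-2-bromophenol | Oc1cc(OCc2ccccc2)ccc1Br | intermediate
3 | 3,4-bis(benzyloxy)benzyl chloride | ClCc1ccc(OCc2ccccc2)c(OCc2ccccc2)c1 | starting material
4 | 4-(benzyloxy)-2-{[3,4-bis(benzyloxy)phenyl]methoxy}-1-bromobenzene | Brc1ccc(OCc2ccccc2)cc1OCc1ccc(OCc2ccccc2)c(OCc2ccccc2)c1 | intermediate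
5 | ethyl 2-[4-(benzyloxy)-2-{[3,4-bis(benzyloxy)phenyl]methoxy}phenyl]acetate | CCOC(=O)Cc1ccc(OCc2ccccc2)cc1OCc1ccc(OCc2ccccc2)c(OCc2ccccc2)c1 | intermediate
6 | ethyl 2-diazo-2-[4-(benzyloxy)-2-{[3,4-bis(benzyloxy)phenyl]methoxy}phenyl]acetate | CCOC(=O)C(=[N+]=[N-])c1ccc(OCc2ccccc2)cc1OCc1ccc(OCc2ccccc2)c(OCc2ccccc2)c1 | intermediate
7 | ethyl (2S,3R)-6-(benzyloxy)-2-[3,4-bis(benzyloxy)phenyl]-2,3-dihydro-1-benzofuran-3-carboxylate (2,3-cis) | CCOC(=O)[C@@H]1c2ccc(OCc3ccccc3)cc2O[C@@H]1c1ccc(OCc2ccccc2)c(OCc2ccccc2)c1 | intermediate (not isolated)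
8 | ethyl (2S,3S)-6-(benzyloxy)-2-[3,4-bis(benzyloxy)phenyl]-2,3-dihydro-1-benzofuran-3-carboxylate (2,3-trans) | CCOC(=O)[C@H]1c2ccc(OCc3ccccc3)cc2O[C@@H]1c1ccc(OCc2ccccc2)c(OCc2ccccc2)c1 | intermediate
9 | (2S,3S)-6-(benzyloxy)-2-[3,4-bis(benzyloxy)phenyl]-2,3-dihydro-1-benzofuran-3-carbaldehyde (trans) | O=C[C@H]1c2ccc(OCc3ccccc3)cc2O[C@@H]1c1ccc(OCc2ccccc2)c(OCc2ccccc2)c1 | intermediate
10 | [(2S,3S)-6-(benzyloxy)-2-[3,4-bis(benzyloxy)phenyl]-2,3-dihydro-1-benzofuran-3-yl]methanediyl diacetate (trans acylal) | CC(=O)OC(OC(C)=O)[C@H]1c2ccc(OCc3ccccc3)cc2O[C@@H]1c1ccc(OCc2ccccc2)c(OCc2ccccc2)c1 | intermediate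
11 | (+)-gallocatechin, (2R,3S) | O[C@H]1Cc2c(O)cc(O)cc2O[C@@H]1c1cc(O)c(O)c(O)c1 | starting material
12 | 5,7,3',4',5'-penta-O-benzyl-(+)-gallocatechin | O[C@H]1Cc2c(OCc3ccccc3)cc(OCc3ccccc3)cc2O[C@@H]1c1cc(OCc2ccccc2)c(OCc2ccccc2)c(OCc2ccccc2)c1 | intermediate
13 | 8-bromo-5,7,3',4',5'-penta-O-benzyl-(+)-gallocatechin | O[C@H]1Cc2c(OCc3ccccc3)cc(OCc3ccccc3)c(Br)c2O[C@@H]1c1cc(OCc2ccccc2)c(OCc2ccccc2)c(OCc2ccccc2)c1 | intermediate
14 | 2,3-trans-3,4-cis-fused 2-methyl-1,3-dioxolan-2-ylium (3,4-acetoxonium) ion of 7,3',4'-tri-O-benzylflavan-3,4-diol, triflate | O(Cc1ccccc1)c1ccc2c(c1)O[C@H](c1ccc(OCc3ccccc3)c(OCc3ccccc3)c1)[C@H]1OC(C)=[O+][C@@H]21.[O-]S(=O)(=O)C(F)(F)F | intermediate (not isolated)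
15 | protected 3-O-acetyl 8-bromo dimer; upper unit (2R,3S,4S), lower unit (2R,3S) | O(Cc1ccccc1)c1ccc2c(c1)O[C@H](c1ccc(OCc3ccccc3)c(OCc3ccccc3)c1)[C@@H](OC(C)=O)[C@@H]2c1c(OCc3ccccc3)c(Br)c2c(c1OCc1ccccc1)C[C@H](O)[C@@H](c1cc(OCc3ccccc3)c(OCc3ccccc3)c(OCc3ccccc3)c1)O2 | intermediate
16 | protected 8-bromo dimer | O(Cc1ccccc1)c1ccc2c(c1)O[C@H](c1ccc(OCc3ccccc3)c(OCc3ccccc3)c1)[C@@H](O)[C@@H]2c1c(OCc3ccccc3)c(Br)c2c(c1OCc1ccccc1)C[C@H](O)[C@@H](c1cc(OCc3ccccc3)c(OCc3ccccc3)c(OCc3ccccc3)c1)O2 | intermediate
17 | target; upper unit (2R,3S,4S), lower unit (2R,3S) | Oc1ccc2c(c1)O[C@H](c1ccc(O)c(O)c1)[C@@H](O)[C@@H]2c1c(O)cc2c(c1O)C[C@H](O)[C@@H](c1cc(O)c(O)c(O)c1)O2 | target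

**Step count and risks**

Total step count: 12. Longest linear sequence: 10 (steps 1–7, 10, 11, 12).

Three steps most likely to fail:

Step 10 (proposed new method). What may go wrong: a 1,2-hydride shift from the benzofuran C3 followed by proton loss (aromatisation to a benzofuran) may outrun the migration of C2. Complete heterolysis of the migrating bond may scramble the configuration at C2. The shift may deliver C2 to the wrong face and so give the 2,3-cis series. Fallback (known chemistry, no rearrangement): it sets out from nucleophile 13 and uses purchased (2R,3R)-(+)-fustin F1. F1 is benzylated on its three phenols (BnBr, K2CO3, DMF) to 7,3',4'-tri-O-benzylfustin F2. F2 is reduced (NaBH4, THF/EtOH, 0 °C) to the 2,3-trans-flavan-3,4-diol F3, whose C4 configuration is irrelevant. F3 is condensed with 13 (BF3·OEt2, CH2Cl2, −78 → 0 °C), the classical flavan-3,4-diol/flavan-3-ol Friedel–Crafts coupling with C8 blocked. This comes back to the route at 16, and step 12 follows.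

Step 5. What may go wrong: the very electron-rich benzylic C–H bond reacts through an early, hydride-transfer-like transition state, so facial discrimination by the chiral catalyst may be poor, or ylide-type side reactions at the ether oxygen may compete. Fallback (resolution instead of asymmetric catalysis): it sets out from 6, which is cyclised with achiral Rh2(OAc)4 (CH2Cl2, rt) and epimerised with NaOEt/EtOH to the racemic trans ester, i.e. 8 together with its enantiomer, ethyl (2R,3R)-6-(benzyloxy)-2-[3,4-bis(benzyloxy)phenyl]-2,3-dihydro-1-benzofuran-3-carboxylate F4. The enantiomers are separated by preparative SFC on a chiral stationary phase. It comes back to the route at 8.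

Step 6. What may go wrong: collapse of the aluminium hemiacetal before work-up may lead to over-reduction, and enolisation of the β-aryloxy aldehyde on work-up or silica may lead to elimination or aromatisation. Fallback (two-step redox instead of half-reduction): it sets out from 8, which is reduced fully (LiAlH4, THF, 0 °C) to the primary alcohol [(2S,3R)-6-(benzyloxy)-2-[3,4-bis(benzyloxy)phenyl]-2,3-dihydro-1-benzofuran-3-yl]methanol F5. F5 is oxidised under neutral conditions (Dess–Martin periodinane, NaHCO3, CH2Cl2, 0 °C) and the crude aldehyde is used directly. It comes back to the route at 9.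

Further compounds
F1 | step 10 | (2R,3R)-(+)-fustin (purchased) | O=C1c2ccc(O)cc2O[C@H](c2ccc(O)c(O)c2)[C@H]1O
F2 | step 10 | (2R,3R)-7,3',4'-tri-O-benzylfustin | O=C1c2ccc(OCc3ccccc3)cc2O[C@H](c2ccc(OCc3ccccc3)c(OCc3ccccc3)c2)[C@H]1O
F3 | step 10 | (2R,3S,4R)-7-(benzyloxy)-2-[3,4-bis(benzyloxy)phenyl]chromane-3,4-diol (2,3-trans-3,4-trans) | O(Cc1ccccc1)c1ccc2c(c1)O[C@H](c1ccc(OCc3ccccc3)c(OCc3ccccc3)c1)[C@@H](O)[C@@H]2O
F4 | step 5 | ethyl (2R,3R)-6-(benzyloxy)-2-[3,4-bis(benzyloxy)phenyl]-2,3-dihydro-1-benzofuran-3-carboxylate (enantiomer of 8) | CCOC(=O)[C@@H]1c2ccc(OCc3ccccc3)cc2O[C@H]1c1ccc(OCc2ccccc2)c(OCc2ccccc2)c1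
F5 | step 6 | [(2S,3R)-6-(benzyloxy)-2-[3,4-bis(benzyloxy)phenyl]-2,3-dihydro-1-benzofuran-3-yl]methanol (trans) | OC[C@H]1c2ccc(OCc3ccccc3)cc2O[C@@H]1c1ccc(OCc2ccccc2)c(OCc2ccccc2)c1
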